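Ring A is disconnected at C5–C6 and C4a–C8a. The contiguous carbons C6, C7, C8 and C8a with their four oxygens, including the vicinal methoxyls on C7 and C8, are the skeleton of dimethyl squarate; C5 (as a benzyl ether), C4a and the C4 ester carbon come from a 2-metallated 3-(benzyloxy)acrylate. Heating the resulting 4-alkenyl-4-hydroxycyclobutenone, a racemic carbinol carrying the acrylate through its α-carbon, opens the four-membered ring to a dienylketene whose 6π-electrocyclisation forms C5–C6 and delivers the hexasubstituted salicylate in one operation. Claisen condensation with the B-ring α-methoxy ketone, acid-induced closure of the pyranone through the C8a oxygen and hydrogenolysis complete the flavone.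

Key step: step 4

Remark: the target has no stereocentre and is achiral, so there is no enantiomer to select; the racemic carbinol centre of 8 and all alkene geometries disappear on aromatisation.

Step 1
Reactants: 1 benzyl alcohol; 2 methyl propiolate
Product: 3 methyl (E)-3-(benzyloxy)acrylate
Conditions: N-methylmorpholine (0.2 equiv), CH2Cl2, 0 °C → rt
Reagents that add atoms: none
Why: Tertiary-amine-catalysed oxa-Michael (conjugate) addition of the alcohol to the propiolate should give the trans β-alkoxyacrylate as the thermodynamically favoured isomer.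

Step 2
Reactants: 3 methyl (E)-3-(benzyloxy)acrylate
Product: 5 methyl (Z)-3-(benzyloxy)-2-iodoacrylate, via iodoacetate adduct 4 (not isolated)
Conditions: NIS (1.2 equiv), AcOH (2 equiv), CH2Cl2, rt; then Et3N (3 equiv), rt
Reagents that add atoms: N-iodosuccinimide, O=C1CCC(=O)N1I
Why: Iodoacetoxylation of the electron-rich enol ether double bond followed by amine-induced elimination of acetic acid (an addition–elimination α-halogenation of a β-alkoxyacrylate) should leave iodine cis to the benzyloxy group, i.e. the Z isomer.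

Step 3
Reactants: 5 methyl (Z)-3-(benzyloxy)-2-iodoacrylate; 6 dimethyl squarate
Product: 8 methyl (E)-3-(benzyloxy)-2-(1-hydroxy-2,3-dimethoxy-4-oxocyclobut-2-en-1-yl)acrylate (racemic), via alkenylmagnesium chloride 7 (not isolated)
Conditions: iPrMgCl·LiCl (1.05 equiv), THF, −78 °C; then 6, −78 → −40 °C; aq. NH4Cl, cold
Reagents that add atoms: none
Why: Iodine–magnesium exchange with the turbo-Grignard reagent should outrun attack on the ester at −78 °C, the magnesiated acrylate has magnesium cis to the benzyloxy group and so cannot undergo anti β-elimination, and Grignard 1,2-addition to one of the two equivalent squarate carbonyls gives the carbinol as a racemate whose stereocentre is erased in step 4.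

Step 4
Reactants: 8 methyl (E)-3-(benzyloxy)-2-(1-hydroxy-2,3-dimethoxy-4-oxocyclobut-2-en-1-yl)acrylate
Product: 11 methyl 2-(benzyloxy)-3,6-dihydroxy-4,5-dimethoxybenzoate, via dienylketene 9 (not isolated), via cyclohexadienone 10 (not isolated)
Conditions: PhMe (degassed, 0.02 M), 110 °C, Ar
Reagents that add atoms: none
Why: Heating triggers conrotatory 4π ring opening of the cyclobutenone (cleavage of the bond between the carbonyl carbon and the carbinol carbon) to dienylketene 9, whose thermal disrotatory 6π-electrocyclisation joins the ketene carbon to the benzyloxy-bearing alkene terminus (the future C5–C6 bond), and enolisation of dienone 10 then gives the aromatic hydroquinone. The closest known reaction type is the thermal ring expansion of squarate-derived 4-alkenyl-4-hydroxycyclobutenones to hydroquinones (Moore rearrangement). The one ring formed, the six-membered carbocycle that becomes ring A, is closed by this 6π-electrocyclisation. No stereocentre results, because the carbinol carbon of 8 and the sp3 carbon of 10 both end as aromatic carbons. The selectivity required is torquoselective outward rotation of the hydroxyl, which places the alkenyl group beside the ketene; it is secured by the donor oxygen on the carbinol carbon, and the acrylate geometry is irrelevant since both isomers converge on the same arene. A hydrogen bond from the enol hydroxyl of 9 to the ester carbonyl should hold the triene in the s-cis conformation needed for closure.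

Step 5
Reactants: 11 methyl 2-(benzyloxy)-3,6-dihydroxy-4,5-dimethoxybenzoate
Product: 12 methyl 2-(benzyloxy)-4,5-dimethoxy-3,6-bis(methoxymethoxy)benzoate
Conditions: NaH (2.5 equiv), MOMCl (3 equiv), DMF, 0 °C → rt, Ar
Reagents that add atoms: chloromethyl methyl ether, COCCl
Why: Williamson-type O-alkylation of both phenoxides with MOMCl (acetal protection) needs no selectivity between the two hydroxyls, ends the air sensitivity of the hydroquinone and leaves an ester with no ionisable ortho group for the Claisen step.

Step 6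
Reactants: 13 3,5-dihydroxy-4-methoxybenzoic acid
Product: 14 benzyl 3,5-bis(benzyloxy)-4-methoxybenzoate
Conditions: BnBr (3.5 equiv), K2CO3, DMF, 60 °C
Reagents that add atoms: benzyl bromide, BrCc1ccccc1
Why: Williamson alkylation of the two phenoxides and of the carboxylate (exhaustive O-benzylation) gives a non-enolisable ester that carries only hydrogenolysable protecting groups.

Step 7
Reactants: 14 benzyl 3,5-bis(benzyloxy)-4-methoxybenzoate; 15 methoxyacetic acid
Product: 18 1-[3,5-bis(benzyloxy)-4-methoxyphenyl]-2-methoxyethan-1-one, via dilithium enediolate 16 (not isolated), via keto acid 17 (not isolated)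
Conditions: 15 (2.2 equiv), LDA (4.4 equiv), THF, −78 → 0 °C; then 14, −78 °C → rt; 2 M HCl, 50 °C
Reagents that add atoms: none
Why: Claisen-type acylation of the carboxylic acid dianion by the non-enolisable aryl ester stops at the doubly deprotonated β-keto acid, which should lose CO2 on acidification and gentle warming to give the α-methoxy ketone (decarboxylative ketone synthesis).

Step 8
Reactants: 12 methyl 2-(benzyloxy)-4,5-dimethoxy-3,6-bis(methoxymethoxy)benzoate; 18 1-[3,5-bis(benzyloxy)-4-methoxyphenyl]-2-methoxyethan-1-one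
Product: 20 1-[2-(benzyloxy)-4,5-dimethoxy-3,6-bis(methoxymethoxy)phenyl]-3-[3,5-bis(benzyloxy)-4-methoxyphenyl]-2-methoxypropane-1,3-dione, via lithium enolate 19 (not isolated)
Conditions: 18 (1.5 equiv), LiHMDS (3 equiv), THF, −78 °C; then 12, −78 → 50 °C; aq. NH4Cl
Reagents that add atoms: none
Why: Crossed Claisen condensation of the preformed ketone enolate with the non-enolisable benzoate is driven forward by deprotonation of the 2-methoxy-1,3-diketone by the excess base, and the MOM caps prevent formation of a deactivating ortho phenoxide; the centre between the carbonyls is of no consequence because it becomes C3 of the flavone.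

Step 9
Reactants: 20 1-[2-(benzyloxy)-4,5-dimethoxy-3,6-bis(methoxymethoxy)phenyl]-3-[3,5-bis(benzyloxy)-4-methoxyphenyl]-2-methoxypropane-1,3-dione
Product: 22 5-(benzyloxy)-2-[3,5-bis(benzyloxy)-4-methoxyphenyl]-6-hydroxy-3,7,8-trimethoxy-4H-chromen-4-one, via dihydroxy diketone 21 (not isolated)
Conditions: conc. HCl, MeOH–THF (degassed), 60 °C, Ar
Reagents that add atoms: none
Why: Acid-catalysed transacetalisation removes both MOM groups, and the freed C8a hydroxyl, the only free oxygen ortho to the aroyl group since C5 stays benzylated, adds to the B-ring carbonyl and loses water (cyclodehydration of a 2-hydroxyphenyl 1,3-diketone) to close the 4-pyranone without regiochemical ambiguity.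

Step 10
Reactants: 22 5-(benzyloxy)-2-[3,5-bis(benzyloxy)-4-methoxyphenyl]-6-hydroxy-3,7,8-trimethoxy-4H-chromen-4-one
Product: 23 5,6,3',5'-tetrahydroxy-3,7,8,4'-tetramethoxyflavone
Conditions: H2 (1 atm), 10% Pd/C, EtOAc–MeOH, rt
Reagents that add atoms: none
Why: Palladium-catalysed hydrogenolysis of the three aryl benzyl ethers should leave the methyl ethers and the conjugated pyranone untouched at balloon pressure and room temperature.

Compound list

1 | benzyl alcohol | OCc1ccccc1 | starting material
2 | methyl propiolate | C#CC(=O)OC | starting material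
3 | methyl (E)-3-(benzyloxy)acrylate | COC(=O)/C=C/OCc1ccccc1 | intermediate
4 | methyl 3-acetoxy-3-(benzyloxy)-2-iodopropanoate (racemic diastereomer mixture, not isolated) | COC(=O)C(I)C(OC(C)=O)OCc1ccccc1 | intermediate
5 | methyl (Z)-3-(benzyloxy)-2-iodoacrylate | COC(=O)/C(I)=C/OCc1ccccc1 | intermediate
6 | dimethyl squarate (3,4-dimethoxycyclobut-3-ene-1,2-dione) | COC1=C(OC)C(=O)C1=O | starting material
7 | [(Z)-1-(benzyloxy)-3-methoxy-3-oxoprop-1-en-2-yl]magnesium chloride (LiCl complex, magnesium cis to benzyloxy, not isolated) | COC(=O)/C([Mg]Cl)=C/OCc1ccccc1 | intermediate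
8 | methyl (E)-3-(benzyloxy)-2-(1-hydroxy-2,3-dimethoxy-4-oxocyclobut-2-en-1-yl)acrylate (racemic carbinol) | COC(=O)/C(=C/OCc1ccccc1)C1(O)C(OC)=C(OC)C1=O | intermediate
9 | methyl (2E,3Z)-2-[(benzyloxy)methylidene]-3-hydroxy-4,5-dimethoxy-6-oxohexa-3,5-dienoate (dienylketene, not isolated) | O=C=C(OC)/C(OC)=C(/O)\C(C(=O)OC)=C/OCc1ccccc1 | intermediate
10 | methyl 6-(benzyloxy)-2-hydroxy-3,4-dimethoxy-5-oxocyclohexa-1,3-diene-1-carboxylate (racemic, not isolated) | COC(=O)C1=C(O)C(OC)=C(OC)C(=O)C1OCc1ccccc1 | intermediate
11 | methyl 2-(benzyloxy)-3,6-dihydroxy-4,5-dimethoxybenzoate | COC(=O)c1c(OCc2ccccc2)c(O)c(OC)c(OC)c1O | intermediate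
12 | methyl 2-(benzyloxy)-4,5-dimethoxy-3,6-bis(methoxymethoxy)benzoate | COCOc1c(OC)c(OC)c(OCOC)c(OCc2ccccc2)c1C(=O)OC | intermediate
13 | 3,5-dihydroxy-4-methoxybenzoic acid | COc1c(O)cc(C(=O)O)cc1O | starting material
14 | benzyl 3,5-bis(benzyloxy)-4-methoxybenzoate | COc1c(OCc2ccccc2)cc(C(=O)OCc2ccccc2)cc1OCc1ccccc1 | intermediate
15 | methoxyacetic acid | COCC(=O)O | starting material
16 | dilithium 2-methoxyethene-1,1-diolate (dianion of 15, not isolated) | COC=C([O-])[O-].[Li+].[Li+] | intermediate
17 | 3-[3,5-bis(benzyloxy)-4-methoxyphenyl]-2-methoxy-3-oxopropanoic acid (racemic, not isolated) | COC(C(=O)O)C(=O)c1cc(OCc2ccccc2)c(OC)c(OCc2ccccc2)c1 | intermediate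
18 | 1-[3,5-bis(benzyloxy)-4-methoxyphenyl]-2-methoxyethan-1-one | COCC(=O)c1cc(OCc2ccccc2)c(OC)c(OCc2ccccc2)c1 | intermediate
19 | lithium (Z)-1-[3,5-bis(benzyloxy)-4-methoxyphenyl]-2-methoxyethen-1-olate (not isolated) | CO/C=C(\[O-])c1cc(OCc2ccccc2)c(OC)c(OCc2ccccc2)c1.[Li+] | intermediate
20 | 1-[2-(benzyloxy)-4,5-dimethoxy-3,6-bis(methoxymethoxy)phenyl]-3-[3,5-bis(benzyloxy)-4-methoxyphenyl]-2-methoxypropane-1,3-dione (racemic at C2, keto–enol mixture) | COCOc1c(OC)c(OC)c(OCOC)c(OCc2ccccc2)c1C(=O)C(OC)C(=O)c1cc(OCc2ccccc2)c(OC)c(OCc2ccccc2)c1 | intermediate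
21 | 1-[2-(benzyloxy)-3,6-dihydroxy-4,5-dimethoxyphenyl]-3-[3,5-bis(benzyloxy)-4-methoxyphenyl]-2-methoxypropane-1,3-dione (not isolated) | COc1c(OC)c(O)c(OCc2ccccc2)c(C(=O)C(OC)C(=O)c2cc(OCc3ccccc3)c(OC)c(OCc3ccccc3)c2)c1O | intermediate
22 | 5-(benzyloxy)-2-[3,5-bis(benzyloxy)-4-methoxyphenyl]-6-hydroxy-3,7,8-trimethoxy-4H-chromen-4-one | COc1c(OCc2ccccc2)cc(-c2oc3c(OC)c(OC)c(O)c(OCc4ccccc4)c3c(=O)c2OC)cc1OCc1ccccc1 | intermediate
23 | 5,6,3',5'-tetrahydroxy-3,7,8,4'-tetramethoxyflavone (5,6-dihydroxy-2-(3,5-dihydroxy-4-methoxyphenyl)-3,7,8-trimethoxy-4H-chromen-4-one; achiral) | COc1c(O)cc(-c2oc3c(OC)c(OC)c(O)c(O)c3c(=O)c2OC)cc1O | target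

Total step count: 10.
Longest linear sequence: 8 steps (steps 1–5, then 8–10); the B-ring branch (steps 6–7) joins at step 8.

Steps most likely to fail

Step 4. The dienylketene may be diverted before it closes: after the minor inward rotation the free carbinol hydroxyl can capture the ketene (butenolide formation). The free hydroquinone may also be lost by air oxidation during isolation. The fallback caps the carbinol oxygen before heating. Setting out from 8, MOMCl/iPr2NEt (cat. Bu4NI, CH2Cl2, at most 40 °C) should give methyl (E)-3-(benzyloxy)-2-[2,3-dimethoxy-1-(methoxymethoxy)-4-oxocyclobut-2-en-1-yl]acrylate F4. Thermolysis in toluene would then pass through methyl (2E,3Z)-2-[(benzyloxy)methylidene]-4,5-dimethoxy-3-(methoxymethoxy)-6-oxohexa-3,5-dienoate F5 and methyl 6-(benzyloxy)-3,4-dimethoxy-2-(methoxymethoxy)-5-oxocyclohexa-1,3-diene-1-carboxylate F6. It should end at methyl 2-(benzyloxy)-3-hydroxy-4,5-dimethoxy-6-(methoxymethoxy)benzoate F7, a monophenol that cannot trap its ketene through oxygen and is not a hydroquinone. MOM protection of its single phenol (NaH, MOMCl, DMF) comes back to the route at 12.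

Step 3. The exchange reagent may attack the ester or the β-carbon of 5 faster than it exchanges iodine, or the magnesiated acrylate may decompose before it adds to the squarate. The fallback takes the ester out of play as a carboxylate. Setting out from 5, saponification (LiOH, THF–H2O) should give (Z)-3-(benzyloxy)-2-iodoacrylic acid F1. Two equivalents of n-BuLi at −90 °C (deprotonation, then iodine–lithium exchange) should give lithium (E)-3-(benzyloxy)-2-lithioacrylate F2, with lithium cis to the benzyloxy group, a carboxylate-protected vinyllithium of the α-lithioacrylate type. Addition of this species to 6 should give (E)-3-(benzyloxy)-2-(1-hydroxy-2,3-dimethoxy-4-oxocyclobut-2-en-1-yl)acrylic acid F3. O-Methylation of the carboxylate (MeI, KHCO3, DMF) comes back to the route at 8.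

Step 8. Acylation of the enolate at the doubly ortho-substituted ester carbonyl may be too slow, so that the enolate is consumed by proton transfer or self-condensation, or the diketone may revert by retro-Claisen cleavage. The fallback moves the electrophile to the aldehyde oxidation level. Setting out from 12, LiAlH4 reduction should give [2-(benzyloxy)-4,5-dimethoxy-3,6-bis(methoxymethoxy)phenyl]methanol F8. Dess–Martin oxidation should give 2-(benzyloxy)-4,5-dimethoxy-3,6-bis(methoxymethoxy)benzaldehyde F9. Aldol addition of enolate 19 at −78 °C should give 3-[2-(benzyloxy)-4,5-dimethoxy-3,6-bis(methoxymethoxy)phenyl]-1-[3,5-bis(benzyloxy)-4-methoxyphenyl]-3-hydroxy-2-methoxypropan-1-one F10 as a diastereomer mixture of no consequence. A second Dess–Martin oxidation of the β-hydroxy ketone comes back to the route at 20.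

Further compounds

F1 | step 3 | (Z)-3-(benzyloxy)-2-iodoacrylic acid | OC(=O)/C(I)=C/OCc1ccccc1
F2 | step 3 | lithium (E)-3-(benzyloxy)-2-lithioacrylate | [Li+].[O-]C(=O)/C([Li])=C/OCc1ccccc1
F3 | step 3 | (E)-3-(benzyloxy)-2-(1-hydroxy-2,3-dimethoxy-4-oxocyclobut-2-en-1-yl)acrylic acid (racemic) | OC(=O)/C(=C/OCc1ccccc1)C1(O)C(OC)=C(OC)C1=O
F4 | step 4 | methyl (E)-3-(benzyloxy)-2-[2,3-dimethoxy-1-(methoxymethoxy)-4-oxocyclobut-2-en-1-yl]acrylate (racemic) | COC(=O)/C(=C/OCc1ccccc1)C1(OCOC)C(OC)=C(OC)C1=O
F5 | step 4 | methyl (2E,3Z)-2-[(benzyloxy)methylidene]-4,5-dimethoxy-3-(methoxymethoxy)-6-oxohexa-3,5-dienoate | O=C=C(OC)/C(OC)=C(/OCOC)\C(C(=O)OC)=C/OCc1ccccc1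
F6 | step 4 | methyl 6-(benzyloxy)-3,4-dimethoxy-2-(methoxymethoxy)-5-oxocyclohexa-1,3-diene-1-carboxylate (racemic) | COC(=O)C1=C(OCOC)C(OC)=C(OC)C(=O)C1OCc1ccccc1
F7 | step 4 | methyl 2-(benzyloxy)-3-hydroxy-4,5-dimethoxy-6-(methoxymethoxy)benzoate | COC(=O)c1c(OCc2ccccc2)c(O)c(OC)c(OC)c1OCOC
F8 | step 8 | [2-(benzyloxy)-4,5-dimethoxy-3,6-bis(methoxymethoxy)phenyl]methanol | COCOc1c(OC)c(OC)c(OCOC)c(OCc2ccccc2)c1CO
F9 | step 8 | 2-(benzyloxy)-4,5-dimethoxy-3,6-bis(methoxymethoxy)benzaldehyde | COCOc1c(OC)c(OC)c(OCOC)c(OCc2ccccc2)c1C=O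
F10 | step 8 | 3-[2-(benzyloxy)-4,5-dimethoxy-3,6-bis(methoxymethoxy)phenyl]-1-[3,5-bis(benzyloxy)-4-methoxyphenyl]-3-hydroxy-2-methoxypropan-1-one (diastereomer mixture) | COCOc1c(OC)c(OC)c(OCOC)c(OCc2ccccc2)c1C(O)C(OC)C(=O)c1cc(OCc2ccccc2)c(OC)c(OCc2ccccc2)c1
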